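Ring A (C1–C5, C10) carries its two functionalised carbons, the C1 carbinol and the methylene-bearing C4, in a 1,4-relationship across the C2–C3 bridge, so it is traced to a cyclohexane-1,4-dione. That dione arises by one-carbon ring expansion of a cyclopentane-1,3-dione: a zinc carbenoid cyclopropanates the dione enolate and strain release opens the donor–acceptor cyclopropane, and since both CO–CH2 bonds give the same product no regiocontrol is needed. The precursor, a methyl-substituted hydrindenedione, follows from a catalytic asymmetric Diels–Alder reaction that sets C10 and a Claisen cyclisation. Hydroboration, methylenation, allylic oxidation and a Z-selective olefination complete the route.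

Key step: step 6

Remarks on the chemistry:
- Positions are numbered as in the eudesmane skeleton of the target: ring A is C1–C5 and C10, ring B is C5–C10, C14 is the angular methyl on C10, C15 is the exocyclic methylene carbon on C4, and β is the face of the angular methyl.
- Assumption: the (S)-configured oxazaborolidinium catalyst of step 2 is taken to give the adduct with the R-configured quaternary carbon; if the sense of induction is the opposite one, the (R)-catalyst is used and nothing else changes.
- Compounds 1, 3, 16 and 18 are taken as purchased.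

Step 1
Reactants: 1 2-chlorobuta-1,3-diene (chloroprene)
Product: 2 2-(propan-2-yl)buta-1,3-diene
Conditions: i-PrMgCl, NiCl2(dppp) (1 mol %; dppp = 1,3-bis(diphenylphosphino)propane), Et2O, 0 °C to reflux; distillation
Reagents that add atoms: isopropylmagnesium chloride CC(C)[Mg]Cl
Why: Nickel-catalysed Kumada cross-coupling of the vinylic C–Cl bond with the secondary Grignard reagent should give the 2-alkylbutadiene; no stereocentre is formed.

Step 2
Reactants: 2 2-(propan-2-yl)buta-1,3-diene; 3 ethyl (2E)-3-methyl-4-oxobut-2-enoate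
Product: 4 ethyl (1R,6R)-6-formyl-6-methyl-3-(propan-2-yl)cyclohex-3-ene-1-carboxylate
Conditions: (S)-3,3-diphenyl-1-(o-tolyl)tetrahydro-1H,3H-pyrrolo[1,2-c][1,3,2]oxazaborole (20 mol %), Tf2NH (20 mol %), CH2Cl2, −78 to −40 °C
Reagents that add atoms: none
Why: Catalytic asymmetric Diels–Alder reaction in which the oxazaborolidinium ion binds the formyl oxygen, the more nucleophilic diene terminus bonds to the ester-bearing β-carbon of 3 (para orientation of the isopropyl-bearing and quaternary carbons), the E-geometry of 3 becomes the trans relationship of formyl and ester groups, and shielding of one dienophile face by the catalyst sets the quaternary carbon (future C10) as R.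

Step 3
Reactants: 4 ethyl (1R,6R)-6-formyl-6-methyl-3-(propan-2-yl)cyclohex-3-ene-1-carboxylate
Product: 5 ethyl (1R,6R)-6-(1-hydroxyethyl)-6-methyl-3-(propan-2-yl)cyclohex-3-ene-1-carboxylate (carbinol epimers)
Conditions: MeMgBr (1.1 equiv), THF, −78 °C; sat. aq NH4Cl at −78 °C; crude product used at once
Reagents that add atoms: methylmagnesium bromide C[Mg]Br
Why: Chemoselective Grignard addition to the aldehyde beside the less electrophilic ester at −78 °C; the new carbinol centre is formed as an epimer mixture that is of no consequence because it is oxidised in step 4.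

Step 4
Reactants: 5 ethyl (1R,6R)-6-(1-hydroxyethyl)-6-methyl-3-(propan-2-yl)cyclohex-3-ene-1-carboxylate
Product: 6 ethyl (1R,6R)-6-acetyl-6-methyl-3-(propan-2-yl)cyclohex-3-ene-1-carboxylate
Conditions: Dess–Martin periodinane, NaHCO3, CH2Cl2, 0 °C to rt
Reagents that add atoms: none
Why: Dess–Martin oxidation of the secondary alcohol under buffered conditions should give the methyl ketone without touching the alkene, the ester or the stereocentres.

Step 5
Reactants: 6 ethyl (1R,6R)-6-acetyl-6-methyl-3-(propan-2-yl)cyclohex-3-ene-1-carboxylate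
Product: 7 (3aR,7aR)-7a-methyl-5-(propan-2-yl)-3a,4,7,7a-tetrahydro-1H-indene-1,3(2H)-dione
Conditions: KOtBu (2.2 equiv), THF, 0 °C to rt; 1 M HCl
Reagents that add atoms: none
Why: Intramolecular Claisen (Dieckmann-type) condensation of the γ-keto ester, in which the methyl ketone enolate attacks the ester and the acidic 1,3-dione is withdrawn as its enolate; C10 is untouched and the ring-fusion CH (future C5) is drawn trans as carried over from 6, but it stays epimerisable and any cis isomer converges in step 6.

Step 6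
Reactants: 7 (3aR,7aR)-7a-methyl-5-(propan-2-yl)-3a,4,7,7a-tetrahydro-1H-indene-1,3(2H)-dione
Product: 9 (4aR,8aR)-4a-methyl-7-(propan-2-yl)-2,3,4a,5,8,8a-hexahydronaphthalene-1,4-dione (15-noreudesm-7-ene-1,4-dione), via zinc cyclopropanolate 8 (not isolated)
Conditions: Et2Zn (3 equiv), CH2I2 (2 equiv), CH2Cl2, 0 °C; sat. aq NH4Cl; then DBU (0.2 equiv), CH2Cl2, rt
Reagents that add atoms: diiodomethane ICI
Why: Et2Zn deprotonates the enolised dione 7 and the zinc enolate takes up CH2 from EtZnCH2I in a Simmons–Smith-type [2+1] methylene transfer, the three-membered ring closing by concerted addition of the carbenoid carbon across the enolate C=C bond to give the donor–acceptor cyclopropanolate 8. Release of cyclopropane strain then drives heterolysis of the bond shared by the three- and five-membered rings (retro-aldol-type fragmentation), which regenerates the ketone and leaves a ring-enlarged zinc enolate, so the cyclopentane-1,3-dione (C10, C1, CH2, C4, C5) becomes the cyclohexane-1,4-dione of ring A. The closest known reaction type is the zinc carbenoid chain extension of β-keto esters and 1,3-diketones to γ-dicarbonyl compounds, which amounts to ring expansion when the dicarbonyl unit is cyclic. No stereocentre is created: C10 is untouched and C5, now α to the C4 ketone, is equilibrated by DBU to the thermodynamically preferred trans ring fusion. The step needs chemoselectivity for the enolate over the trisubstituted C7=C8 alkene, which the far higher nucleophilicity of the enolate and a limited carbenoid charge at 0 °C should secure. Regioselectivity is not needed because insertion into either CO–CH2 bond gives the same dione.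

Step 7
Reactants: 9 15-noreudesm-7-ene-1,4-dione
Product: 11 15-noreudesmane-1β,4β,8α-triol, via tris-boron adduct 10 (not isolated)
Conditions: BH3·THF (5 equiv), THF, 0 °C to rt; then 3 M NaOH, 30% H2O2, 0 °C to rt
Reagents that add atoms: hydrogen peroxide OO
Why: Borane reduction of both ketones and hydroboration–oxidation of the alkene in one operation: hydride reaches C1 axially from the α-face (1β-OH), the angular methyl blocks the β-face at C4 and C8 so that C4 gives the axial 4β-alcohol, and syn addition of H–B across C7=C8 from the α-face with boron on the less substituted C8 gives, after oxidation with retention, the 8α-alcohol and the 7β-isopropyl group.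

Step 8
Reactants: 11 15-noreudesmane-1β,4β,8α-triol
Product: 12 1β,8α-bis(tert-butyldimethylsilyloxy)-15-noreudesman-4β-ol
Conditions: TBSCl (2.5 equiv), imidazole, DMF, 40 °C
Reagents that add atoms: tert-butyldimethylsilyl chloride CC(C)(C)[Si](C)(C)Cl
Why: Sterically controlled silylation: the equatorial 1β- and 8α-hydroxyls should react with TBSCl, whereas the axial 4β-hydroxyl, syn-1,3-diaxial to the angular methyl, is left free.

Step 9
Reactants: 12 1β,8α-bis(tert-butyldimethylsilyloxy)-15-noreudesman-4β-ol
Product: 13 1β,8α-bis(tert-butyldimethylsilyloxy)-15-noreudesman-4-one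
Conditions: Dess–Martin periodinane, NaHCO3, CH2Cl2, rt
Reagents that add atoms: none
Why: Dess–Martin oxidation of the remaining hindered axial alcohol gives the C4 ketone; C5, again α to a carbonyl, keeps the preferred trans fusion.

Step 10
Reactants: 13 1β,8α-bis(tert-butyldimethylsilyloxy)-15-noreudesman-4-one
Product: 14 1β,8α-bis(tert-butyldimethylsilyloxy)eudesm-4(15)-ene
Conditions: Ph3PCH3Br, KOtBu, THF, 0 to 60 °C
Reagents that add atoms: methyltriphenylphosphonium bromide C[P+](c1ccccc1)(c1ccccc1)c1ccccc1.[Br-]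
Why: Wittig methylenation of the C4 ketone installs C15; any base-induced equilibration at C5 converges on the trans-fused ketone before olefination, after which C5 is fixed.

Step 11
Reactants: 14 1β,8α-bis(tert-butyldimethylsilyloxy)eudesm-4(15)-ene
Product: 15 1β,8α-bis(tert-butyldimethylsilyloxy)eudesm-4(15)-en-3α-ol
Conditions: SeO2 (0.5 equiv), t-BuOOH (3 equiv), CH2Cl2, 0 °C to rt
Reagents that add atoms: selenium dioxide O=[Se]=O (catalytic oxygen carrier); tert-butyl hydroperoxide CC(C)(C)OO (terminal oxidant)
Why: Selenium dioxide allylic oxidation (ene reaction, then [2,3]-sigmatropic shift) should attack the allylic CH2 at C3 in preference to the tertiary C5–H and deliver oxygen axially on the α-face, giving the 3α-alcohol.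

Step 12
Reactants: 15 1β,8α-bis(tert-butyldimethylsilyloxy)eudesm-4(15)-en-3α-ol; 16 (diphenoxyphosphoryl)acetic acid
Product: 17 1β,8α-bis(tert-butyldimethylsilyloxy)eudesm-4(15)-en-3β-yl (diphenoxyphosphoryl)acetate
Conditions: PPh3, DIAD, toluene, 0 °C to rt
Reagents that add atoms: none
Why: Mitsunobu esterification, in which the carboxylate of 16 displaces the activated axial 3α-oxyphosphonium group by SN2 and so inverts C3 to the equatorial 3β-ester.

Step 13
Reactants: 18 3,4-dihydroxybenzaldehyde
Product: 19 3,4-bis(tert-butyldimethylsilyloxy)benzaldehyde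
Conditions: TBSCl (2.5 equiv), imidazole, DMF, rt
Reagents that add atoms: tert-butyldimethylsilyl chloride CC(C)(C)[Si](C)(C)Cl
Why: Standard silylation of both phenols; no stereocentre is involved.

Step 14
Reactants: 17 1β,8α-bis(tert-butyldimethylsilyloxy)eudesm-4(15)-en-3β-yl (diphenoxyphosphoryl)acetate; 19 3,4-bis(tert-butyldimethylsilyloxy)benzaldehyde
Product: 20 1β,8α-bis(tert-butyldimethylsilyloxy)eudesm-4(15)-en-3β-yl (2Z)-3-[3,4-bis(tert-butyldimethylsilyloxy)phenyl]prop-2-enoate
Conditions: NaH, THF, −78 °C; then 19, −78 to −20 °C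
Reagents that add atoms: none
Why: Horner–Wadsworth–Emmons olefination with a diaryl phosphonoacetate, whose electron-poor aryloxy groups speed collapse of the kinetically formed syn adduct so that the Z-enoate should predominate.

Step 15
Reactants: 20 1β,8α-bis(tert-butyldimethylsilyloxy)eudesm-4(15)-en-3β-yl (2Z)-3-[3,4-bis(tert-butyldimethylsilyloxy)phenyl]prop-2-enoate
Product: 21 (1R,3S,5S,7R,8S,10R)-1β,8α-dihydroxyeudesm-4(15)-en-3β-yl (2Z)-3-(3,4-dihydroxyphenyl)prop-2-enoate (CNP0264533.2)
Conditions: HF·pyridine, pyridine, THF, 0 °C to rt, in the dark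
Reagents that add atoms: none
Why: Fluoride-mediated cleavage of the two aryl and two secondary silyl ethers under buffered acidic conditions should leave the allylic Z-enoate, the exocyclic alkene and all stereocentres untouched, and the absence of base avoids acyl migration to the 1-hydroxyl.

Compound list

1 | 2-chlorobuta-1,3-diene (chloroprene) | C=CC(Cl)=C | starting material
2 | 2-(propan-2-yl)buta-1,3-diene | C=CC(=C)C(C)C | intermediate
3 | ethyl (2E)-3-methyl-4-oxobut-2-enoate | CCOC(=O)/C=C(\C)C=O | starting material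
4 | ethyl (1R,6R)-6-formyl-6-methyl-3-(propan-2-yl)cyclohex-3-ene-1-carboxylate | O=C[C@]1(C)CC=C(C(C)C)C[C@H]1C(=O)OCC | intermediate
5 | ethyl (1R,6R)-6-(1-hydroxyethyl)-6-methyl-3-(propan-2-yl)cyclohex-3-ene-1-carboxylate (carbinol epimers) | CC(O)[C@]1(C)CC=C(C(C)C)C[C@H]1C(=O)OCC | intermediate
6 | ethyl (1R,6R)-6-acetyl-6-methyl-3-(propan-2-yl)cyclohex-3-ene-1-carboxylate | CC(=O)[C@]1(C)CC=C(C(C)C)C[C@H]1C(=O)OCC | intermediate
7 | (3aR,7aR)-7a-methyl-5-(propan-2-yl)-3a,4,7,7a-tetrahydro-1H-indene-1,3(2H)-dione | O=C1CC(=O)[C@]2(C)CC=C(C(C)C)C[C@@H]12 | intermediate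
8 | ethylzinc cyclopropanolate of the tricyclic donor–acceptor cyclopropane (shown for methylene transfer to the C4 side on the face anti to the angular methyl; the C1-side regioisomer converges on 9) | CC[Zn]O[C@@]12C[C@@H]1C(=O)[C@]3(C)CC=C(C(C)C)C[C@@H]23 | intermediate (not isolated)
9 | (4aR,8aR)-4a-methyl-7-(propan-2-yl)-2,3,4a,5,8,8a-hexahydronaphthalene-1,4-dione (15-noreudesm-7-ene-1,4-dione) | O=C1CCC(=O)[C@]2(C)CC=C(C(C)C)C[C@@H]12 | intermediate
10 | tris-boron adduct (1β- and 4β-boryloxy, 8α-boryl) | BO[C@H]1CC[C@@H](OB)[C@]2(C)C[C@H](B)[C@@H](C(C)C)C[C@@H]12 | intermediate (not isolated)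
11 | 15-noreudesmane-1β,4β,8α-triol | O[C@H]1CC[C@@H](O)[C@]2(C)C[C@H](O)[C@@H](C(C)C)C[C@@H]12 | intermediate
12 | 1β,8α-bis(tert-butyldimethylsilyloxy)-15-noreudesman-4β-ol | O[C@H]1CC[C@@H](O[Si](C)(C)C(C)(C)C)[C@]2(C)C[C@H](O[Si](C)(C)C(C)(C)C)[C@@H](C(C)C)C[C@@H]12 | intermediate
13 | 1β,8α-bis(tert-butyldimethylsilyloxy)-15-noreudesman-4-one | O=C1CC[C@@H](O[Si](C)(C)C(C)(C)C)[C@]2(C)C[C@H](O[Si](C)(C)C(C)(C)C)[C@@H](C(C)C)C[C@@H]12 | intermediate
14 | 1β,8α-bis(tert-butyldimethylsilyloxy)eudesm-4(15)-ene | C=C1CC[C@@H](O[Si](C)(C)C(C)(C)C)[C@]2(C)C[C@H](O[Si](C)(C)C(C)(C)C)[C@@H](C(C)C)C[C@@H]12 | intermediate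
15 | 1β,8α-bis(tert-butyldimethylsilyloxy)eudesm-4(15)-en-3α-ol | C=C1[C@H](O)C[C@@H](O[Si](C)(C)C(C)(C)C)[C@]2(C)C[C@H](O[Si](C)(C)C(C)(C)C)[C@@H](C(C)C)C[C@@H]12 | intermediate
16 | (diphenoxyphosphoryl)acetic acid | OC(=O)CP(=O)(Oc1ccccc1)Oc1ccccc1 | starting material
17 | 1β,8α-bis(tert-butyldimethylsilyloxy)eudesm-4(15)-en-3β-yl (diphenoxyphosphoryl)acetate | C=C1[C@@H](OC(=O)CP(=O)(Oc2ccccc2)Oc2ccccc2)C[C@@H](O[Si](C)(C)C(C)(C)C)[C@]2(C)C[C@H](O[Si](C)(C)C(C)(C)C)[C@@H](C(C)C)C[C@@H]12 | intermediate
18 | 3,4-dihydroxybenzaldehyde | O=Cc1ccc(O)c(O)c1 | starting material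
19 | 3,4-bis(tert-butyldimethylsilyloxy)benzaldehyde | O=Cc1ccc(O[Si](C)(C)C(C)(C)C)c(O[Si](C)(C)C(C)(C)C)c1 | intermediate
20 | 1β,8α-bis(tert-butyldimethylsilyloxy)eudesm-4(15)-en-3β-yl (2Z)-3-[3,4-bis(tert-butyldimethylsilyloxy)phenyl]prop-2-enoate | C=C1[C@@H](OC(=O)/C=C\c2ccc(O[Si](C)(C)C(C)(C)C)c(O[Si](C)(C)C(C)(C)C)c2)C[C@@H](O[Si](C)(C)C(C)(C)C)[C@]2(C)C[C@H](O[Si](C)(C)C(C)(C)C)[C@@H](C(C)C)C[C@@H]12 | intermediate
21 | (1R,3S,5S,7R,8S,10R)-1β,8α-dihydroxyeudesm-4(15)-en-3β-yl (2Z)-3-(3,4-dihydroxyphenyl)prop-2-enoate | C=C1[C@@H](OC(=O)/C=C\c2ccc(O)c(O)c2)C[C@@H](O)[C@]2(C)C[C@H](O)[C@@H](C(C)C)C[C@@H]12 | target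

Total step count: 15. Longest linear sequence: 14 steps (steps 1–12, 14 and 15; step 13 is a one-step side branch).

Steps most likely to fail

Step 6. Methylene transfer to the non-chelated zinc enolate of the cyclic dione may be slow or incomplete, and excess carbenoid may then cyclopropanate the C7=C8 alkene. The fallback sets out from 7 and comes back at 9. It isolates the donor–acceptor cyclopropane in place of the one-pot enolate homologation: O-silylation of 7 (TBSOTf, Et3N, CH2Cl2, −78 °C) should give (3aR,7aR)-3-(tert-butyldimethylsilyloxy)-7a-methyl-5-(propan-2-yl)-3a,4,7,7a-tetrahydro-1H-inden-1-one F1. Simmons–Smith cyclopropanation of its enol ether bond with a slight excess of the Furukawa reagent (Et2Zn, CH2I2, CH2Cl2, 0 °C) should give the tricyclic silyloxycyclopropyl ketone F2, which can be purified. Fluoride-triggered fragmentation (TBAF, AcOH, THF) followed by DBU equilibration then gives 9.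

Step 2. The trisubstituted enal and the weakly activated alkyl diene may turn over poorly under the chiral catalyst, or the facial discrimination may be insufficient. The fallback sets out from 2 and 3 and comes back at 4, replacing catalyst control by resolution. Cycloaddition promoted by the achiral Lewis acid Me2AlCl (CH2Cl2, −78 °C) gives the racemate, that is 4 together with its enantiomer ethyl (1S,6S)-6-formyl-6-methyl-3-(propan-2-yl)cyclohex-3-ene-1-carboxylate F3. Acetalisation with (1R,2R)-1,2-diphenylethane-1,2-diol (PPTS, benzene, azeotropic removal of water) gives the diastereomeric acetals, the (4R,5R)-4,5-diphenyl-1,3-dioxolane of 4 F4 and the (4R,5R)-4,5-diphenyl-1,3-dioxolane of the enantiomer F5. These are separated by chromatography or crystallisation, and mild acid hydrolysis of F4 (PPTS, acetone–water) returns enantiopure 4.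

Step 12. SN2′ capture of the carboxylate at C15, or elimination to the diene, may compete with direct inversion at the hindered allylic carbinol. The fallback sets out from 15 and comes back at 17, inverting C3 by oxidation and reduction in place of displacement. Dess–Martin oxidation should give the α-methylene ketone 1β,8α-bis(tert-butyldimethylsilyloxy)eudesm-4(15)-en-3-one F6. Luche reduction (NaBH4, CeCl3·7H2O, MeOH, −78 °C), with axial hydride delivery from the α-face, should give the equatorial alcohol 1β,8α-bis(tert-butyldimethylsilyloxy)eudesm-4(15)-en-3β-ol F7. Carbodiimide esterification with 16 (DCC, DMAP cat., CH2Cl2) then gives 17.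

Further compounds

F1 | step 6 | (3aR,7aR)-3-(tert-butyldimethylsilyloxy)-7a-methyl-5-(propan-2-yl)-3a,4,7,7a-tetrahydro-1H-inden-1-one | O=C1C=C(O[Si](C)(C)C(C)(C)C)[C@@H]2CC(C(C)C)=CC[C@@]12C
F2 | step 6 | tricyclic silyloxycyclopropyl ketone (tert-butyldimethylsilyl analogue of 8) | CC(C)(C)[Si](C)(C)O[C@@]12C[C@@H]1C(=O)[C@]3(C)CC=C(C(C)C)C[C@@H]23
F3 | step 2 | ethyl (1S,6S)-6-formyl-6-methyl-3-(propan-2-yl)cyclohex-3-ene-1-carboxylate (enantiomer of 4) | O=C[C@@]1(C)CC=C(C(C)C)C[C@@H]1C(=O)OCC
F4 | step 2 | ethyl (1R,6R)-6-[(4R,5R)-4,5-diphenyl-1,3-dioxolan-2-yl]-6-methyl-3-(propan-2-yl)cyclohex-3-ene-1-carboxylate | C1(O[C@H](c2ccccc2)[C@@H](c2ccccc2)O1)[C@]3(C)CC=C(C(C)C)C[C@H]3C(=O)OCC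
F5 | step 2 | ethyl (1S,6S)-6-[(4R,5R)-4,5-diphenyl-1,3-dioxolan-2-yl]-6-methyl-3-(propan-2-yl)cyclohex-3-ene-1-carboxylate | C1(O[C@H](c2ccccc2)[C@@H](c2ccccc2)O1)[C@@]3(C)CC=C(C(C)C)C[C@@H]3C(=O)OCC
F6 | step 12 | 1β,8α-bis(tert-butyldimethylsilyloxy)eudesm-4(15)-en-3-one | C=C1C(=O)C[C@@H](O[Si](C)(C)C(C)(C)C)[C@]2(C)C[C@H](O[Si](C)(C)C(C)(C)C)[C@@H](C(C)C)C[C@@H]12
F7 | step 12 | 1β,8α-bis(tert-butyldimethylsilyloxy)eudesm-4(15)-en-3β-ol | C=C1[C@@H](O)C[C@@H](O[Si](C)(C)C(C)(C)C)[C@]2(C)C[C@H](O[Si](C)(C)C(C)(C)C)[C@@H](C(C)C)C[C@@H]12
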